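## The problem

5-Methoxy-(+)-isolariciresinol (26) is a 1-aryltetralin. Ring A (C4a–C8a, OMe on C6, OH on C7) is fused to a carbocycle whose sp3 carbons carry a 4-hydroxy-3,5-dimethoxyphenyl group (C1), two hydroxymethyl groups (C2, C3) and two hydrogens (C4). The three contiguous stereocentres are (1S,2R,3R), i.e. 1,2-trans-2,3-trans, so all three substituents are equatorial on the half-chair. C1 is a diarylmethine with no activating group beside it; it cannot be corrected once made, so it must be set absolutely and is then the only centre available to direct the others. C2 and C3 each carry a carbon that can pass through the carbonyl oxidation level, so both can be equilibrated toward the all-equatorial arrangement. The two phenols (one a 2,6-dimethoxyphenol, easily oxidised to a quinone methide) and the alkoxy-rich rings do not tolerate ozone, strong oxidants or hot acid, so they must be masked and the late steps kept mild. The feature that makes the key step possible is the pair C2/C3: a carboxyl on C2 and a vinyl group on C3 across a new C2–C3 bond is what an ester-enolate Claisen rearrangement leaves, and C1, C8a, C4a and C4 can serve as the tether that makes that rearrangement close the ring.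

## Retrosynthesis

**26 ⇒ 25 ⇒ 24.** The phenols are traced back to benzyl ethers (25), which survive base, hydride, Pd(0), Ru and Os chemistry and leave by neutral hydrogenolysis. The two CH2OH groups are traced back to the aldehyde (C3) and methyl ester (C2) of 24. No skeletal bond is cut; the gain is that C3 is now α to an aldehyde and C2 α to an ester.

**24 ⇒ 23 ⇒ 21 ⇒ 20.** C3 is inverted retrosynthetically (24 from its 2,3-cis epimer 23), and the formyl group is traced back to a vinyl group (21, and its acid 20). The inversion is planned, not optional: as argued below, the ring-forming step can only deliver C2 and C3 cis. Osmium/periodate cleavage is preferred to ozone because of the electron-rich rings.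

**20 ⇒ 17 (key disconnection).** The C2–C3 bond is cut and the vinyl terminus is reconnected to the carboxyl oxygen, giving the benzo-fused ten-membered (E)-allylic lactone 17.
- Against the neighbouring cuts: breaking C1–C8a would make C1 under cationic conditions, and breaking C1–C2 with C3–C4 would need an o-quinodimethane. The C2–C3 cut is the only one that leaves C1 as an ordinary, separately made stereocentre.
- Simplification: 17 has one stereocentre (C1) and opens to an acyclic hydroxy acid; the allylic oxygen-bearing carbon is a traceless template removed later with the alkene.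
- Asked of the forward reaction: enolisation at the α-CH2 only, a [3,3] shift through the only array the ring allows, and relay of C1 to C2 through the face of the ketene acetal that bonds.
- Stereochemical consequence: in the ketene acetal the ring holds the lactone oxygen cis to C1, and the alkene is E. The system is the analogue of a (Z,E)-cyclodeca-1,5-diene and must react through a chair, in which the two tether atoms C1 and C4 are about 60° apart across the forming bond. A boat, the array followed by (Z)-alkenyl lactones in this reaction type, would put them about 120° apart, which the o-phenylene bridge cannot span. The chair gives 2,3-cis, hence the inversion above.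

**17 ⇒ 15 ⇒ 14.** The lactone acyl C–O bond is cut to the seco acid 15 and its ethyl ester 14. Closing at the ester keeps the alkene geometry fixed beforehand. The forward reaction must beat oligomerisation in a medium ring.

**14 ⇒ 12 + 13; 12 ⇒ 10 + 11.** The C=C bond of the allylic alcohol is cut by cross-metathesis into allylarene 12 and (Z)-but-2-ene-1,4-diol 13. The aryl–allyl bond is cut into aryl bromide 10 and allyltributylstannane 11. The bromine of the starting aldehyde thus marks C4a from the outset and the four-carbon arm is assembled from two commercial pieces.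

**10 ⇒ 9 + 5; 9 ⇒ 7 + 8; 7 ⇒ 6; 5 ⇒ 2 ⇒ 1.** The C1–syringyl bond is cut by asymmetric conjugate arylation of cinnamate 9 with boronic acid 5; this is the only step that sets absolute configuration. 9 comes from aldehyde 7 and ylide 8; 7 is O-benzylated 6-bromoisovanillin 6. 5 comes from 4-bromo-2,6-dimethoxyphenol 1 through benzyl ether 2. The aldehyde carbon of 6 becomes C1, so OMe ends para to C8a and OH para to C4a, as in 26.

## Roads not taken

**Alternative 1:** lactol carbon as linchpin for twofold Friedel–Crafts arylation.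
- Cut: C1–C8a and C1–aryl together, so C1 becomes the lactol carbon of A1.
- Forward: acid ionises A1 at C1; the oxocarbenium ion is arylated by ring A (para to its OMe, six-membered closure) and by 2,6-dimethoxyphenol A2 (para to its OH), and the oxolane opens to give A3, one hydrogenolysis from the target.
- Merits: two C–C bonds and the carbocycle in one operation; the syringyl phenol needs no protection; C2 and C3 arrive ready-made; the endgame is one step against five here. In length and convergence this road is better.
- Weak points: 2,3-trans in the tetralin translates into a 3,4-cis oxolane in A1, the less stable arrangement, and the centre next to the lactol carbon is α to a masked aldehyde, so it can drift under the acid that triggers the cascade and is then locked. One internal and one external arylation must occur at the same carbon, against twofold capture by A2. C1 is formed under cationic conditions beside benzyl ethers and very electron-rich arenes (transbenzylation), with its configuration resting on induction from C2 alone.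
- Comparison: the chosen plan is longer, but sets C1 with a catalyst before any ring exists, uses no cation chemistry, and leaves both new centres correctable.

**Alternative 2:** one-carbon ring expansion of a 3-arylindanone.
- Cut: C2–C3 and C3–C4 by excising C3, giving trans-indanone A4 and ethyl diazoacetate A5.
- Forward: Lewis acid activation, addition of A5 to the carbonyl carbon and 1,2-shift of C2 with loss of N2 give β-keto ester A6.
- Merits: 3-arylindanones are accessible in enantioenriched form. C2 is α to the ketone in A4 and C3 lies between two carbonyls in A6, so both settle trans thermodynamically without a separate operation; in this respect it is better than the chosen plan, which must invert C3 deliberately. The C4 ketone could leave in the final hydrogenolysis.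
- Weak points: the ketone is an aryl ketone deactivated by the para-benzyloxy group. Migration must be by C2 and not by the electron-rich aryl carbon, and aryl migration would place the new carbon on the wrong side of the carbonyl with no means of repair. Enolisation of A4 invites β-elimination of the benzyloxy group. A carbonyl absent from the target has to be carried and removed.
- Comparison: similar length; the chosen plan's main uncertainty is stereochemical and repairable by epimerisation, this one's is regiochemical and not repairable.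

**Alternative 3:** aryl-o-quinodimethane Diels–Alder onto a menthyloxybutenolide.
- Cut: C1–C2 and C3–C4.
- Forward: thermolysis opens benzocyclobutene A7 conrotatorily, aryl outward, to (E)-o-quinodimethane A8, which adds endo to (5R)-5-menthyloxybutenolide A9 on the face away from the menthyloxy group to give all-cis adduct A10.
- Merits: two C–C bonds, the ring and all three stereocentres in one step; absolute control from a cheap auxiliary; the regiochemistry follows the usual "ortho" preference. Per step this is the strongest of the four plans, and the chosen plan (one bond, two centres) does not match it.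
- Weak points: A7 with this oxygenation is itself a multistep target and needs high temperature to open. A10 is 1,2-cis and its cis-fused lactone locks C2, so the acetal lactone must be opened before C2 can be inverted. The auxiliary has to be removed and the acetal carbon reduced.
- Comparison: the C2 inversion costs no more than the C3 inversion needed in the chosen plan, so no advantage is claimed there, and overall length is probably similar. The chosen plan offers catalytic control of the one non-correctable centre, commercial building blocks joined by cross-couplings, and no thermolysis.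

Key step: step 10

Assumption: the ligand antipode in step 5 is assigned from the accepted model for Rh(I)–BINAP arylations, in which the (S)-ligand delivers aryl to the α-si face of an (E)-enoate; (S)-10 needs the α-re face, hence (R)-BINAP, and the other antipode would be used unchanged if the first analysis showed the opposite sense.

## Route

Step 1
Reactants: 1 4-bromo-2,6-dimethoxyphenol
Product: 2 2-(benzyloxy)-5-bromo-1,3-dimethoxybenzene
Conditions: BnBr, K2CO3, DMF, 50 °C
Reagents that add atoms: benzyl bromide BrCc1ccccc1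
Why: Williamson ether synthesis; the phenoxide is hindered but benzyl bromide is an unhindered, reactive electrophile.

Step 2
Reactants: 2 2-(benzyloxy)-5-bromo-1,3-dimethoxybenzene
Product: 5 [4-(benzyloxy)-3,5-dimethoxyphenyl]boronic acid, via aryllithium 3 (not isolated), via lithium triisopropoxyborate 4 (not isolated)
Conditions: n-BuLi, THF, −78 °C; B(OiPr)3, −78 °C → rt; 1 M HCl
Reagents that add atoms: triisopropyl borate CC(C)OB(OC(C)C)OC(C)C; water O
Why: Bromine–lithium exchange is faster than any deprotonation at −78 °C, and borate trapping followed by hydrolysis is the standard route to arylboronic acids.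

Step 3
Reactants: 6 2-bromo-5-hydroxy-4-methoxybenzaldehyde (6-bromoisovanillin)
Product: 7 5-(benzyloxy)-2-bromo-4-methoxybenzaldehyde
Conditions: BnBr, K2CO3, DMF, rt
Reagents that add atoms: benzyl bromide BrCc1ccccc1
Why: Williamson ether synthesis on an acidic phenol; the aldehyde and aryl bromide are inert to carbonate.

Step 4
Reactants: 7 5-(benzyloxy)-2-bromo-4-methoxybenzaldehyde; 8 ethyl (triphenylphosphoranylidene)acetate
Product: 9 ethyl (2E)-3-[5-(benzyloxy)-2-bromo-4-methoxyphenyl]prop-2-enoate
Conditions: toluene, 80 °C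
Reagents that add atoms: none
Why: Wittig olefination with a stabilised ylide, which should give the (E)-cinnamate needed for a single sense of induction in step 5.

Step 5
Reactants: 9 ethyl (2E)-3-[5-(benzyloxy)-2-bromo-4-methoxyphenyl]prop-2-enoate; 5 [4-(benzyloxy)-3,5-dimethoxyphenyl]boronic acid
Product: 10 ethyl (3S)-3-[5-(benzyloxy)-2-bromo-4-methoxyphenyl]-3-[4-(benzyloxy)-3,5-dimethoxyphenyl]propanoate
Conditions: [Rh(OH)((R)-binap)]2 (3 mol % Rh), 5 (2.5 equiv), dioxane/H2O 10:1, 60 °C
Reagents that add atoms: none
Why: Hayashi–Miyaura conjugate arylation; the aryl–Rh(I) species adds to the enoate face chosen by the ligand and the oxa-π-allyl rhodium is protonated by water, setting C1 as (S). Rh(I) leaves the aryl bromide untouched.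

Step 6
Reactants: 10 ethyl (3S)-3-[5-(benzyloxy)-2-bromo-4-methoxyphenyl]-3-[4-(benzyloxy)-3,5-dimethoxyphenyl]propanoate; 11 allyltributylstannane
Product: 12 ethyl (3S)-3-[5-(benzyloxy)-4-methoxy-2-(prop-2-en-1-yl)phenyl]-3-[4-(benzyloxy)-3,5-dimethoxyphenyl]propanoate
Conditions: Pd2(dba)3 (1.5 mol %), P(t-Bu)3 (6 mol %), CsF, dioxane, 80 °C
Reagents that add atoms: none
Why: Stille coupling; the bulky electron-rich phosphine handles the hindered, electron-rich aryl bromide and fluoride activates the stannane. C1 is not acidic enough to be touched.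

Step 7
Reactants: 12 ethyl (3S)-3-[5-(benzyloxy)-4-methoxy-2-(prop-2-en-1-yl)phenyl]-3-[4-(benzyloxy)-3,5-dimethoxyphenyl]propanoate; 13 (Z)-but-2-ene-1,4-diol
Product: 14 ethyl (3S)-3-{5-(benzyloxy)-2-[(2E)-4-hydroxybut-2-en-1-yl]-4-methoxyphenyl}-3-[4-(benzyloxy)-3,5-dimethoxyphenyl]propanoate
Conditions: 13 (4 equiv), Hoveyda–Grubbs II (5 mol %), 1,4-benzoquinone (10 mol %), CH2Cl2, 40 °C
Reagents that add atoms: none
Why: Olefin cross-metathesis of a terminal allylarene with an excess of a symmetrical internal alkene; secondary metathesis should favour the (E)-alkene, and benzoquinone suppresses migration of the allyl double bond into conjugation.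

Step 8
Reactants: 14 ethyl (3S)-3-{5-(benzyloxy)-2-[(2E)-4-hydroxybut-2-en-1-yl]-4-methoxyphenyl}-3-[4-(benzyloxy)-3,5-dimethoxyphenyl]propanoate
Product: 15 (3S)-3-{5-(benzyloxy)-2-[(2E)-4-hydroxybut-2-en-1-yl]-4-methoxyphenyl}-3-[4-(benzyloxy)-3,5-dimethoxyphenyl]propanoic acid
Conditions: LiOH, THF/MeOH/H2O, rt; then 1 M HCl to pH 3, 0 °C
Reagents that add atoms: lithium hydroxide [Li+].[OH-]
Why: Ester saponification; C1 is β to the carboxyl and is not epimerisable, and the allylic alcohol tolerates brief cold dilute acid.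

Step 9
Reactants: 15 (3S)-3-{5-(benzyloxy)-2-[(2E)-4-hydroxybut-2-en-1-yl]-4-methoxyphenyl}-3-[4-(benzyloxy)-3,5-dimethoxyphenyl]propanoic acid
Product: 17 (1S,6E)-11-(benzyloxy)-1-[4-(benzyloxy)-3,5-dimethoxyphenyl]-10-methoxy-1,2,5,8-tetrahydro-3H-4-benzoxecin-3-one (benzo-fused ten-membered (E)-allylic lactone), via mixed anhydride 16 (not isolated)
Conditions: 2,4,6-trichlorobenzoyl chloride, Et3N, THF, rt; then slow addition to DMAP, toluene, 90 °C (about 1 mM)
Reagents that add atoms: none
Why: Yamaguchi macrolactonisation; the o-phenylene unit and the (E)-alkene remove rotors from the seco acid, and high dilution favours ring closure over intermolecular acylation.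

Step 10
Reactants: 17 (1S,6E)-11-(benzyloxy)-1-[4-(benzyloxy)-3,5-dimethoxyphenyl]-10-methoxy-1,2,5,8-tetrahydro-3H-4-benzoxecin-3-one
Product: 20 (1S,2S,3R)-7-(benzyloxy)-1-[4-(benzyloxy)-3,5-dimethoxyphenyl]-3-ethenyl-6-methoxy-1,2,3,4-tetrahydronaphthalene-2-carboxylic acid (1,2-trans-2,3-cis), via silyl ketene acetal 18 (not isolated), via silyl ester 19 (not isolated)
Conditions: LDA, THF, −78 °C; TBSCl, DMPU, −78 °C → rt; toluene, 90 °C; then 1 M HCl/THF, rt
Reagents that add atoms: none
Why: Ireland–Claisen rearrangement run as a transannular four-atom ring contraction, the known reaction type for macrocyclic allylic lactones: LDA removes an α-proton of 17, O-silylation gives ketene acetal 18, and a concerted suprafacial [3,3] shift forms C2–C3 while the allylic O–CH2 bond breaks, leaving silyl ester 19, which is hydrolysed to 20 on work-up. The six-membered ring closes across the ten-membered ring between the ketene acetal carbon and the distal alkene carbon, with C1–C8a–C4a–C4 as the tether (10 → 6). In 18 the ring holds the lactone oxygen cis to C1 on the new C=C and the alkene is E, so the array is the counterpart of a (Z,E)-cyclodeca-1,5-diene and must be chair-like: C1 is axial-like on C2 and C4 equatorial-like on C3, about 60° apart, which the o-phenylene tether spans, whereas a boat would hold them about 120° apart, out of its reach. That chair fixes C3 cis to C2 (carboxyl equatorial, vinyl axial on the forming half-chair). C2 is set relative to C1 by the face of the ketene acetal that bonds: the aryl group on C1 should take the pseudoequatorial site, because the pseudoaxial one is syn-axial to the allyl fragment arriving at C3, and this gives the 1,2-trans acid. The step therefore needs facial selectivity relayed from C1 and site-selective enolisation; the first rests on that 1,3-diaxial contact, the second on the α-CH2 being far more acidic than the benzylic C1–H and C4–H2. Either facial isomer is one base epimerisation away from the all-trans series.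

Step 11
Reactants: 20 (1S,2S,3R)-7-(benzyloxy)-1-[4-(benzyloxy)-3,5-dimethoxyphenyl]-3-ethenyl-6-methoxy-1,2,3,4-tetrahydronaphthalene-2-carboxylic acid
Product: 21 methyl (1S,2S,3R)-7-(benzyloxy)-1-[4-(benzyloxy)-3,5-dimethoxyphenyl]-3-ethenyl-6-methoxy-1,2,3,4-tetrahydronaphthalene-2-carboxylate
Conditions: MeI, K2CO3, DMF, rt
Reagents that add atoms: iodomethane CI
Why: Carboxylate O-alkylation; carbonate is too weak to enolise the ester, so C2 is not disturbed.

Step 12
Reactants: 21 methyl (1S,2S,3R)-7-(benzyloxy)-1-[4-(benzyloxy)-3,5-dimethoxyphenyl]-3-ethenyl-6-methoxy-1,2,3,4-tetrahydronaphthalene-2-carboxylate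
Product: 23 methyl (1S,2R,3S)-7-(benzyloxy)-1-[4-(benzyloxy)-3,5-dimethoxyphenyl]-3-formyl-6-methoxy-1,2,3,4-tetrahydronaphthalene-2-carboxylate (2,3-cis), via vicinal diol 22 (not isolated)
Conditions: OsO4 (2 mol %), NaIO4, 2,6-lutidine, dioxane/H2O 3:1, rt
Reagents that add atoms: osmium tetroxide O=[Os](=O)(=O)=O; sodium periodate [Na+].[O-]I(=O)(=O)=O
Why: Lemieux–Johnson oxidative cleavage (dihydroxylation, then periodate glycol cleavage); it is chosen over ozonolysis because it leaves the electron-rich rings and benzyl ethers alone, and lutidine buffers the medium.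

Step 13
Reactants: 23 methyl (1S,2R,3S)-7-(benzyloxy)-1-[4-(benzyloxy)-3,5-dimethoxyphenyl]-3-formyl-6-methoxy-1,2,3,4-tetrahydronaphthalene-2-carboxylate
Product: 24 methyl (1S,2R,3R)-7-(benzyloxy)-1-[4-(benzyloxy)-3,5-dimethoxyphenyl]-3-formyl-6-methoxy-1,2,3,4-tetrahydronaphthalene-2-carboxylate (1,2-trans-2,3-trans)
Conditions: DBU, CH2Cl2, rt
Reagents that add atoms: none
Why: Base-mediated epimerisation α to the aldehyde through its enolate; the formyl group moves from axial to equatorial so that all three substituents are equatorial, which sets C3 under thermodynamic control. DBU is too weak to enolise the ester, so C2 stays.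

Step 14
Reactants: 24 methyl (1S,2R,3R)-7-(benzyloxy)-1-[4-(benzyloxy)-3,5-dimethoxyphenyl]-3-formyl-6-methoxy-1,2,3,4-tetrahydronaphthalene-2-carboxylate
Product: 25 [(1S,2R,3R)-7-(benzyloxy)-1-[4-(benzyloxy)-3,5-dimethoxyphenyl]-6-methoxy-1,2,3,4-tetrahydronaphthalene-2,3-diyl]dimethanol
Conditions: LiAlH4, THF, 0 °C → rt
Reagents that add atoms: none
Why: Hydride reduction of aldehyde and ester to the two primary alcohols; the aldehyde is reduced faster than it can enolise, so C3 is kept.

Step 15
Reactants: 25 [(1S,2R,3R)-7-(benzyloxy)-1-[4-(benzyloxy)-3,5-dimethoxyphenyl]-6-methoxy-1,2,3,4-tetrahydronaphthalene-2,3-diyl]dimethanol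
Product: 26 5-methoxy-(+)-isolariciresinol, (6R,7R,8S)-8-(4-hydroxy-3,5-dimethoxyphenyl)-6,7-bis(hydroxymethyl)-3-methoxy-5,6,7,8-tetrahydronaphthalen-2-ol
Conditions: H2 (1 atm), 10 % Pd/C, EtOAc/MeOH, rt
Reagents that add atoms: none
Why: Hydrogenolysis of both aryl benzyl ethers under neutral conditions; the diarylmethine C–C bonds and the primary alcohols are not cleaved.

## Compound list

1 | 4-bromo-2,6-dimethoxyphenol | COc1cc(Br)cc(OC)c1O | starting material
2 | 2-(benzyloxy)-5-bromo-1,3-dimethoxybenzene | COc1cc(Br)cc(OC)c1OCc1ccccc1 | intermediate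
3 | [4-(benzyloxy)-3,5-dimethoxyphenyl]lithium (not isolated) | [Li]c1cc(OC)c(OCc2ccccc2)c(OC)c1 | intermediate
4 | lithium [4-(benzyloxy)-3,5-dimethoxyphenyl]tri(propan-2-yloxy)borate (not isolated) | [Li+].CC(C)O[B-](OC(C)C)(OC(C)C)c1cc(OC)c(OCc2ccccc2)c(OC)c1 | intermediate
5 | [4-(benzyloxy)-3,5-dimethoxyphenyl]boronic acid | COc1cc(B(O)O)cc(OC)c1OCc1ccccc1 | intermediate
6 | 2-bromo-5-hydroxy-4-methoxybenzaldehyde (6-bromoisovanillin) | COc1cc(Br)c(C=O)cc1O | starting material
7 | 5-(benzyloxy)-2-bromo-4-methoxybenzaldehyde | COc1cc(Br)c(C=O)cc1OCc1ccccc1 | intermediate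
8 | ethyl (triphenylphosphoranylidene)acetate | CCOC(=O)C=P(c1ccccc1)(c1ccccc1)c1ccccc1 | starting material
9 | ethyl (2E)-3-[5-(benzyloxy)-2-bromo-4-methoxyphenyl]prop-2-enoate | CCOC(=O)/C=C/c1cc(OCc2ccccc2)c(OC)cc1Br | intermediate
10 | ethyl (3S)-3-[5-(benzyloxy)-2-bromo-4-methoxyphenyl]-3-[4-(benzyloxy)-3,5-dimethoxyphenyl]propanoate | COc1cc(Br)c(cc1OCc1ccccc1)[C@H](c1cc(OC)c(OCc2ccccc2)c(OC)c1)CC(=O)OCC | intermediate
11 | allyltributylstannane | C=CC[Sn](CCCC)(CCCC)CCCC | starting material
12 | ethyl (3S)-3-[5-(benzyloxy)-4-methoxy-2-(prop-2-en-1-yl)phenyl]-3-[4-(benzyloxy)-3,5-dimethoxyphenyl]propanoate | COc1cc(CC=C)c(cc1OCc1ccccc1)[C@H](c1cc(OC)c(OCc2ccccc2)c(OC)c1)CC(=O)OCC | intermediate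
13 | (Z)-but-2-ene-1,4-diol | OC/C=C\CO | starting material
14 | ethyl (3S)-3-{5-(benzyloxy)-2-[(2E)-4-hydroxybut-2-en-1-yl]-4-methoxyphenyl}-3-[4-(benzyloxy)-3,5-dimethoxyphenyl]propanoate | COc1cc(C/C=C/CO)c(cc1OCc1ccccc1)[C@H](c1cc(OC)c(OCc2ccccc2)c(OC)c1)CC(=O)OCC | intermediate
15 | (3S)-3-{5-(benzyloxy)-2-[(2E)-4-hydroxybut-2-en-1-yl]-4-methoxyphenyl}-3-[4-(benzyloxy)-3,5-dimethoxyphenyl]propanoic acid | COc1cc(C/C=C/CO)c(cc1OCc1ccccc1)[C@H](c1cc(OC)c(OCc2ccccc2)c(OC)c1)CC(=O)O | intermediate
16 | mixed anhydride of 15 with 2,4,6-trichlorobenzoic acid (not isolated) | COc1cc(C/C=C/CO)c(cc1OCc1ccccc1)[C@H](c1cc(OC)c(OCc2ccccc2)c(OC)c1)CC(=O)OC(=O)c1c(Cl)cc(Cl)cc1Cl | intermediate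
17 | (1S,6E)-11-(benzyloxy)-1-[4-(benzyloxy)-3,5-dimethoxyphenyl]-10-methoxy-1,2,5,8-tetrahydro-3H-4-benzoxecin-3-one | COc1cc2c(cc1OCc1ccccc1)[C@H](c1cc(OC)c(OCc3ccccc3)c(OC)c1)CC(=O)OC/C=C/C2 | intermediate
18 | tert-butyldimethylsilyl ketene acetal of 17, ring oxygen cis to C1 (not isolated) | COc1cc2c(cc1OCc1ccccc1)[C@H](c1cc(OC)c(OCc3ccccc3)c(OC)c1)/C=C(O[Si](C)(C)C(C)(C)C)\OC/C=C/C2 | intermediate
19 | tert-butyldimethylsilyl ester of 20 (not isolated) | COc1cc2c(cc1OCc1ccccc1)[C@H](c1cc(OC)c(OCc3ccccc3)c(OC)c1)[C@@H](C(=O)O[Si](C)(C)C(C)(C)C)[C@@H](C=C)C2 | intermediate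
20 | (1S,2S,3R)-7-(benzyloxy)-1-[4-(benzyloxy)-3,5-dimethoxyphenyl]-3-ethenyl-6-methoxy-1,2,3,4-tetrahydronaphthalene-2-carboxylic acid | COc1cc2c(cc1OCc1ccccc1)[C@H](c1cc(OC)c(OCc3ccccc3)c(OC)c1)[C@@H](C(=O)O)[C@@H](C=C)C2 | intermediate
21 | methyl (1S,2S,3R)-7-(benzyloxy)-1-[4-(benzyloxy)-3,5-dimethoxyphenyl]-3-ethenyl-6-methoxy-1,2,3,4-tetrahydronaphthalene-2-carboxylate | COc1cc2c(cc1OCc1ccccc1)[C@H](c1cc(OC)c(OCc3ccccc3)c(OC)c1)[C@@H](C(=O)OC)[C@@H](C=C)C2 | intermediate
22 | methyl (1S,2R,3S)-7-(benzyloxy)-1-[4-(benzyloxy)-3,5-dimethoxyphenyl]-3-(1,2-dihydroxyethyl)-6-methoxy-1,2,3,4-tetrahydronaphthalene-2-carboxylate, either carbinol epimer (not isolated) | COc1cc2c(cc1OCc1ccccc1)[C@H](c1cc(OC)c(OCc3ccccc3)c(OC)c1)[C@@H](C(=O)OC)[C@@H](C(O)CO)C2 | intermediate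
23 | methyl (1S,2R,3S)-7-(benzyloxy)-1-[4-(benzyloxy)-3,5-dimethoxyphenyl]-3-formyl-6-methoxy-1,2,3,4-tetrahydronaphthalene-2-carboxylate | COc1cc2c(cc1OCc1ccccc1)[C@H](c1cc(OC)c(OCc3ccccc3)c(OC)c1)[C@@H](C(=O)OC)[C@@H](C=O)C2 | intermediate
24 | methyl (1S,2R,3R)-7-(benzyloxy)-1-[4-(benzyloxy)-3,5-dimethoxyphenyl]-3-formyl-6-methoxy-1,2,3,4-tetrahydronaphthalene-2-carboxylate | COc1cc2c(cc1OCc1ccccc1)[C@H](c1cc(OC)c(OCc3ccccc3)c(OC)c1)[C@@H](C(=O)OC)[C@H](C=O)C2 | intermediate
25 | [(1S,2R,3R)-7-(benzyloxy)-1-[4-(benzyloxy)-3,5-dimethoxyphenyl]-6-methoxy-1,2,3,4-tetrahydronaphthalene-2,3-diyl]dimethanol | COc1cc2c(cc1OCc1ccccc1)[C@H](c1cc(OC)c(OCc3ccccc3)c(OC)c1)[C@@H](CO)[C@H](CO)C2 | intermediate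
26 | 5-methoxy-(+)-isolariciresinol | COc1cc2c(cc1O)[C@H](c1cc(OC)c(O)c(OC)c1)[C@@H](CO)[C@H](CO)C2 | target

## Step count and least certain steps

Total: 15 steps. Longest linear sequence: 13 steps (steps 3–15 from 6); steps 1–2 are the side branch to 5, which joins at step 5.

**Step 10 (key step).** The most likely failure is incomplete facial discrimination at the ketene acetal, because the preference for the pseudoequatorial aryl group rests on a single 1,3-diaxial contact in a flexible medium ring. The fallback replaces kinetic relay by thermodynamic correction at C2. It sets out from 17: the rearrangement is run as before, and the facial isomer formed beside 20 is (1S,2R,3S)-7-(benzyloxy)-1-[4-(benzyloxy)-3,5-dimethoxyphenyl]-3-ethenyl-6-methoxy-1,2,3,4-tetrahydronaphthalene-2-carboxylic acid F1 (all-cis). This is esterified with MeI/K2CO3 to its methyl ester F2, and F2 is cleaved with OsO4/NaIO4 to the all-cis methyl 3-formyl-2-carboxylate F3. Treatment of F3 with NaOMe in MeOH inverts the ester-bearing C2, which is flanked by two cis substituents, and the fallback comes back to the route at 24.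

**Step 9.** Intermolecular acylation (diolide and oligomer formation) may outrun ring closure, because closing a ten-membered ring that contains an (E)-alkene costs strain. The fallback closes the ring at the alkene instead of at the ester. It sets out from 12: saponification gives (3S)-3-[5-(benzyloxy)-4-methoxy-2-(prop-2-en-1-yl)phenyl]-3-[4-(benzyloxy)-3,5-dimethoxyphenyl]propanoic acid F4, and alkylation with allyl bromide/K2CO3 gives its prop-2-en-1-yl ester F5. Ring-closing metathesis of F5 (Grubbs II, toluene, 80 °C, high dilution) should give 17 and/or its (6Z)-isomer, the (Z)-lactone F6. F6 carries a (Z)-alkene and must rearrange through the boat-like array, again to a 2,3-cis acid (20 or F1), and both converge on 24. The fallback comes back at 17, or for F6 at 20.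

**Step 13.** Epimerisation may stop short of completion, because a formyl group on C3 of a tetralin has only one syn-axial hydrogen to escape and its equatorial preference is small. The fallback moves the equilibration to a diester, where the preference is larger. It sets out from 23: Pinnick oxidation (NaClO2, NaH2PO4, 2-methylbut-2-ene) gives (1S,2R,3S)-2-(methoxycarbonyl)-tetralin-3-carboxylic acid F7, and MeI/K2CO3 gives the 2,3-cis dimethyl diester F8. NaOMe in MeOH equilibrates F8 to the all-trans dimethyl diester F9, and LiAlH4 reduction of F9 comes back to the route at 25.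

**Step 5.** Carbometalation at the β-carbon beside the ortho-bromo substituent may be slow, so that protodeboronation of the electron-rich boronic acid consumes 5 and conversion and selectivity suffer. The fallback uses a doubly activated acceptor. It sets out from 7: Knoevenagel condensation with Meldrum's acid gives 5-{[5-(benzyloxy)-2-bromo-4-methoxyphenyl]methylidene}-2,2-dimethyl-1,3-dioxane-4,6-dione F10. Rhodium-catalysed asymmetric arylation of F10 with 5 gives the (S)-diarylmethyl Meldrum's acid F11, and heating F11 in ethanol/pyridine (ring opening and decarboxylation) comes back to the route at 10.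

## Further compounds

F1 | step 10 | (1S,2R,3S)-7-(benzyloxy)-1-[4-(benzyloxy)-3,5-dimethoxyphenyl]-3-ethenyl-6-methoxy-1,2,3,4-tetrahydronaphthalene-2-carboxylic acid (all-cis) | COc1cc2c(cc1OCc1ccccc1)[C@H](c1cc(OC)c(OCc3ccccc3)c(OC)c1)[C@H](C(=O)O)[C@H](C=C)C2
F2 | step 10 | methyl ester of F1 | COc1cc2c(cc1OCc1ccccc1)[C@H](c1cc(OC)c(OCc3ccccc3)c(OC)c1)[C@H](C(=O)OC)[C@H](C=C)C2
F3 | step 10 | methyl (1S,2S,3R)-7-(benzyloxy)-1-[4-(benzyloxy)-3,5-dimethoxyphenyl]-3-formyl-6-methoxy-1,2,3,4-tetrahydronaphthalene-2-carboxylate (all-cis) | COc1cc2c(cc1OCc1ccccc1)[C@H](c1cc(OC)c(OCc3ccccc3)c(OC)c1)[C@H](C(=O)OC)[C@H](C=O)C2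
F4 | step 9 | (3S)-3-[5-(benzyloxy)-4-methoxy-2-(prop-2-en-1-yl)phenyl]-3-[4-(benzyloxy)-3,5-dimethoxyphenyl]propanoic acid | COc1cc(CC=C)c(cc1OCc1ccccc1)[C@H](c1cc(OC)c(OCc2ccccc2)c(OC)c1)CC(=O)O
F5 | step 9 | prop-2-en-1-yl ester of F4 | COc1cc(CC=C)c(cc1OCc1ccccc1)[C@H](c1cc(OC)c(OCc2ccccc2)c(OC)c1)CC(=O)OCC=C
F6 | step 9 | (1S,6Z)-11-(benzyloxy)-1-[4-(benzyloxy)-3,5-dimethoxyphenyl]-10-methoxy-1,2,5,8-tetrahydro-3H-4-benzoxecin-3-one | COc1cc2c(cc1OCc1ccccc1)[C@H](c1cc(OC)c(OCc3ccccc3)c(OC)c1)CC(=O)OC/C=C\C2
F7 | step 13 | (1S,2R,3S)-7-(benzyloxy)-1-[4-(benzyloxy)-3,5-dimethoxyphenyl]-6-methoxy-2-(methoxycarbonyl)-1,2,3,4-tetrahydronaphthalene-3-carboxylic acid (2,3-cis) | COc1cc2c(cc1OCc1ccccc1)[C@H](c1cc(OC)c(OCc3ccccc3)c(OC)c1)[C@@H](C(=O)OC)[C@@H](C(=O)O)C2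
F8 | step 13 | dimethyl (1S,2R,3S)-7-(benzyloxy)-1-[4-(benzyloxy)-3,5-dimethoxyphenyl]-6-methoxy-1,2,3,4-tetrahydronaphthalene-2,3-dicarboxylate (2,3-cis) | COc1cc2c(cc1OCc1ccccc1)[C@H](c1cc(OC)c(OCc3ccccc3)c(OC)c1)[C@@H](C(=O)OC)[C@@H](C(=O)OC)C2
F9 | step 13 | dimethyl (1S,2R,3R)-7-(benzyloxy)-1-[4-(benzyloxy)-3,5-dimethoxyphenyl]-6-methoxy-1,2,3,4-tetrahydronaphthalene-2,3-dicarboxylate (all-trans) | COc1cc2c(cc1OCc1ccccc1)[C@H](c1cc(OC)c(OCc3ccccc3)c(OC)c1)[C@@H](C(=O)OC)[C@H](C(=O)OC)C2
F10 | step 5 | 5-{[5-(benzyloxy)-2-bromo-4-methoxyphenyl]methylidene}-2,2-dimethyl-1,3-dioxane-4,6-dione | CC1(C)OC(=O)C(=Cc2cc(OCc3ccccc3)c(OC)cc2Br)C(=O)O1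
F11 | step 5 | 5-{(S)-[5-(benzyloxy)-2-bromo-4-methoxyphenyl][4-(benzyloxy)-3,5-dimethoxyphenyl]methyl}-2,2-dimethyl-1,3-dioxane-4,6-dione | COc1cc(Br)c(cc1OCc1ccccc1)[C@H](c1cc(OC)c(OCc2ccccc2)c(OC)c1)C1C(=O)OC(C)(C)OC1=O
A1 | alternative 1 | (3R,4R)-4-[4-(benzyloxy)-3-methoxybenzyl]-3-[(benzyloxy)methyl]oxolan-2-ol (3,4-cis lactol, anomeric mixture) | OC1OC[C@H](Cc2ccc(OCc3ccccc3)c(OC)c2)[C@@H]1COCc1ccccc1
A2 | alternative 1 | 2,6-dimethoxyphenol | COc1cccc(OC)c1O
A3 | alternative 1 | target skeleton with the ring-A phenol and the C2 hydroxymethyl as benzyl ethers | COc1cc2c(cc1OCc1ccccc1)[C@H](c1cc(OC)c(O)c(OC)c1)[C@@H](COCc1ccccc1)[C@H](CO)C2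
A4 | alternative 2 | trans-(2S,3S)-5-(benzyloxy)-3-[4-(benzyloxy)-3,5-dimethoxyphenyl]-2-[(benzyloxy)methyl]-6-methoxyindan-1-one | COc1cc2c(cc1OCc1ccccc1)[C@H](c1cc(OC)c(OCc3ccccc3)c(OC)c1)[C@@H](COCc1ccccc1)C2=O
A5 | alternative 2 | ethyl diazoacetate | CCOC(=O)C=[N+]=[N-]
A6 | alternative 2 | ethyl 1-aryl-2-(benzyloxymethyl)-4-oxotetralin-3-carboxylate (trans,trans) | COc1cc2c(cc1OCc1ccccc1)[C@H](c1cc(OC)c(OCc3ccccc3)c(OC)c1)[C@@H](COCc1ccccc1)[C@H](C(=O)OCC)C2=O
A7 | alternative 3 | 4-(benzyloxy)-7-[4-(benzyloxy)-3,5-dimethoxyphenyl]-3-methoxybicyclo[4.2.0]octa-1,3,5-triene (1-arylbenzocyclobutene) | COc1cc2c(cc1OCc1ccccc1)C(c1cc(OC)c(OCc3ccccc3)c(OC)c1)C2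
A8 | alternative 3 | (E)-α-aryl-o-quinodimethane from A7 | COC1=CC(=C)/C(=C/c2cc(OC)c(OCc3ccccc3)c(OC)c2)C=C1OCc1ccccc1
A9 | alternative 3 | (5R)-5-[(1R,2S,5R)-menthyloxy]furan-2(5H)-one | O=C1C=C[C@H](O[C@@H]2C[C@H](C)CC[C@H]2C(C)C)O1
A10 | alternative 3 | all-cis endo adduct, cis-fused menthyl acetal lactone | COc1cc2c(cc1OCc1ccccc1)[C@H](c1cc(OC)c(OCc3ccccc3)c(OC)c1)[C@@H]1C(=O)O[C@@H](O[C@@H]3C[C@H](C)CC[C@H]3C(C)C)[C@@H]1C2
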